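**Plan**

1. Retrosynthesis: the two aryl O–Si bonds are cut last. Ring A is then cut at C4a–C8a, C5–C6 and C7–C8, which opens rings A and C together and leaves a tethered diyne and triisopropylsilyl ethynyl ether.
2. Enabling feature: ring A is a 1,2,3,4-tetrasubstituted benzene in which O1 on C8a and the oxygen on C7 flank the lavandulyl-bearing C8, C4a carries the C4 carbonyl, and C5 and C6 are CH. This is the sum of an ynol ether (C8a≡C8), a siloxyalkyne (C7≡C6) and an ynone (C4a≡C5), the first and third already linked through O1–C2–C3–C4 of ring C.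
3. The diyne is cut at C8–CH2 (alkoxyacetylide plus lavandulyl triflate), O1–C8a (alkoxide plus trichloroethylene), C4–C4a (acetylide plus aldehyde) and C2–C3 (allylboration of the aryl aldehyde).
4. Forward order: aryl aldehyde, C2 carbinol, dichlorovinyl ether as masked ynol ether, chain shortening to the aldehyde, silyl-capped alkynyl carbinol, ynol ether with the lavandulyl chain, ynone; rings C and A then form together in the rhodium step and desilylation ends the route.
5. Stereochemistry: C2 (S) comes from a reagent-controlled Brown allylboration, the lavandulyl centre from an Evans deconjugative alkylation. Both are in place before the key step and are not touched afterwards.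

Key step: step 14

Remark: the lavandulyl stereocentre keeps one spatial arrangement throughout; its CIP label is S while the neighbouring CH2 carries oxygen (imide, lavandulol, triflate) and R once that CH2 is bonded to the alkyne or arene carbon.
Remark: (−)-B-allyldiisopinocampheylborane and lithium (trimethylsilyl)acetylide are taken as the purchased solutions. Because aryl silyl ethers are the most fluoride-labile silyl ethers, the route avoids any fluoride step before the end and carries the ynol ether as its acid-stable dichlorovinyl precursor through the chain-shortening steps.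

**Route**

Step 1
Reactants: 1 4-hydroxy-2-methoxybenzaldehyde; 2 chlorotriisopropylsilane
Product: 3 2-methoxy-4-(triisopropylsilyloxy)benzaldehyde
Conditions: iPr3SiCl, imidazole, DMF, rt
Reagents that add atoms: chlorotriisopropylsilane, CC(C)[Si](Cl)(C(C)C)C(C)C
Why: Imidazole-promoted O-silylation of the phenol should give an aryl TIPS ether that tolerates potassium hydride, butyllithium, periodate and cationic rhodium and is removed in the last step together with the second silyl group.

Step 2
Reactants: 3 2-methoxy-4-(triisopropylsilyloxy)benzaldehyde; 4 (−)-B-allyldiisopinocampheylborane (reagent from (+)-α-pinene)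
Product: 6 (1S)-1-[2-methoxy-4-(triisopropylsilyloxy)phenyl]but-3-en-1-ol, via borinate ester 5 (not isolated)
Conditions: (−)-Ipc2B(allyl), Et2O–pentane, −78 °C; then ethanolamine, rt
Reagents that add atoms: (−)-B-allyldiisopinocampheylborane (allyl group), C=CCB([C@@H]1C[C@@H]2C[C@H]([C@H]1C)C2(C)C)[C@@H]1C[C@@H]2C[C@H]([C@H]1C)C2(C)C
Why: Brown allylboration through a chair Zimmerman–Traxler transition state, in which the reagent derived from (+)-α-pinene delivers the allyl group to the Si face of the aldehyde, should set the carbinol centre (the later C2) as S under reagent control.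

Step 3
Reactants: 6 (1S)-1-[2-methoxy-4-(triisopropylsilyloxy)phenyl]but-3-en-1-ol; 7 trichloroethylene
Product: 9 {4-[(1S)-1-{[(E)-1,2-dichloroethenyl]oxy}but-3-en-1-yl]-3-methoxyphenoxy}triisopropylsilane, via potassium alkoxide 8 (not isolated)
Conditions: KH, THF, 0 °C; then Cl2C=CHCl, −50 °C → rt
Reagents that add atoms: trichloroethylene, ClC=C(Cl)Cl
Why: The potassium alkoxide should add to dichloroacetylene formed in situ from trichloroethylene (first half of the trichloroethylene route to alkynyl ethers), which forms the O1–C8a bond without touching the C–O stereocentre and stores the ynol ether as an acid- and oxidant-tolerant dichlorovinyl ether.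

Step 4
Reactants: 9 the (S)-dichlorovinyl ether; 10 sodium periodate
Product: 12 (3S)-3-{[(E)-1,2-dichloroethenyl]oxy}-3-[2-methoxy-4-(triisopropylsilyloxy)phenyl]propanal, via diol 11 (not isolated)
Conditions: OsO4 (cat.), NaIO4, 2,6-lutidine, dioxane–H2O, rt
Reagents that add atoms: sodium periodate (terminal oxidant, oxygen relayed by catalytic OsO4), [Na+].[O-]I(=O)(=O)=O
Why: Lemieux–Johnson oxidation (osmium-catalysed dihydroxylation and periodate cleavage) should cut the electron-rich monosubstituted alkene to the aldehyde while the chlorine-deactivated enol ether double bond and the arene are left alone.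

Step 5
Reactants: 12 the (S)-aldehyde; 13 lithium (trimethylsilyl)acetylide; 14 chlorotrimethylsilane
Product: 16 (1S,3RS)-1-{[(E)-1,2-dichloroethenyl]oxy}-1-[2-methoxy-4-(triisopropylsilyloxy)phenyl]-3-(trimethylsilyloxy)-5-(trimethylsilyl)pent-4-yne, via lithium alkoxide 15 (not isolated)
Conditions: LiC≡CSiMe3, THF, −78 °C; then Me3SiCl, −78 → 0 °C
Reagents that add atoms: lithium (trimethylsilyl)acetylide, [Li]C#C[Si](C)(C)C; chlorotrimethylsilane, C[Si](C)(C)Cl
Why: 1,2-Addition of the lithium acetylide to the aldehyde and in situ O-silylation of the alkoxide should give the doubly Me3Si-capped alkynyl carbinol, whose new carbinol centre needs no control because it becomes the C4 carbonyl in step 12 and whose O–H and ≡C–H are thereby masked against butyllithium.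

Step 6
Reactants: 17 (S)-4-benzyloxazolidin-2-one; 18 3-methylbut-2-enoyl chloride
Product: 20 (4S)-4-benzyl-3-(3-methylbut-2-enoyl)oxazolidin-2-one, via lithium oxazolidinide 19 (not isolated)
Conditions: n-BuLi, THF, −78 °C; then the acid chloride, −78 → 0 °C
Reagents that add atoms: 3-methylbut-2-enoyl chloride, CC(C)=CC(Cl)=O
Why: N-Acylation of the lithiated Evans oxazolidinone with the acid chloride at −78 °C should give the imide without deconjugation of the enoyl group.

Step 7
Reactants: 20 (4S)-4-benzyl-3-(3-methylbut-2-enoyl)oxazolidin-2-one; 21 prenyl bromide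
Product: 23 (4S)-4-benzyl-3-[(2S)-5-methyl-2-(prop-1-en-2-yl)hex-4-enoyl]oxazolidin-2-one, via sodium dienolate 22 (not isolated)
Conditions: NaHMDS, THF, −78 °C; then prenyl bromide, −78 → −40 °C
Reagents that add atoms: prenyl bromide, CC(C)=CCBr
Why: Evans alkylation in its deconjugative variant, in which γ-deprotonation gives the sodium-chelated (Z)-dienolate that is alkylated at Cα on the face opposite the benzyl group, should set the lavandulyl stereocentre as S under auxiliary control and move the double bond into the isopropenyl position.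

Step 8
Reactants: 23 the alkylated imide
Product: 24 (S)-lavandulol, (2S)-5-methyl-2-(prop-1-en-2-yl)hex-4-en-1-ol
Conditions: LiBH4, H2O (1 equiv), Et2O, 0 °C
Reagents that add atoms: none
Why: Reductive cleavage of the N-acyl oxazolidinone with lithium borohydride should give the primary alcohol without epimerisation at the α-carbon and return the auxiliary.

Step 9
Reactants: 24 (S)-lavandulol; 25 trifluoromethanesulfonic anhydride
Product: 26 (S)-lavandulyl trifluoromethanesulfonate
Conditions: Tf2O, 2,6-lutidine, CH2Cl2, −78 °C; cold filtration, used at once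
Reagents that add atoms: trifluoromethanesulfonic anhydride, O=S(=O)(OS(=O)(=O)C(F)(F)F)C(F)(F)F
Why: Sulfonylation of the primary alcohol with triflic anhydride should give the triflate, chosen because the SN2 reaction at this β-branched carbon in step 10 has to run below −20 °C, and the stereocentre is not involved.

Step 10
Reactants: 16 the silyl-capped dichlorovinyl ether; 26 (S)-lavandulyl trifluoromethanesulfonate
Product: 29 (1S,3RS)-1-[2-methoxy-4-(triisopropylsilyloxy)phenyl]-1-{[(4R)-7-methyl-4-(prop-1-en-2-yl)oct-6-en-1-yn-1-yl]oxy}-3-(trimethylsilyloxy)-5-(trimethylsilyl)pent-4-yne, via chloroalkynyl ether 27 (not isolated), via lithium alkynyl ether 28 (not isolated)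
Conditions: n-BuLi (2.3 equiv), THF, −78 → −40 °C; then 26, THF–DMPU, −78 → −20 °C
Reagents that add atoms: (S)-lavandulyl trifluoromethanesulfonate, C=C(C)[C@H](CC=C(C)C)COS(=O)(=O)C(F)(F)F
Why: Dehydrochlorination and chlorine–lithium exchange with two equivalents of butyllithium should turn the dichlorovinyl ether into the lithium alkoxyacetylide, whose SN2 C-alkylation by the primary triflate (second half of the trichloroethylene alkynyl ether synthesis) forms the C8–CH2 bond with both stereocentres as spectators.

Step 11
Reactants: 29 the silyl-capped ynol ether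
Product: 30 (3RS,5S)-5-[2-methoxy-4-(triisopropylsilyloxy)phenyl]-5-{[(4R)-7-methyl-4-(prop-1-en-2-yl)oct-6-en-1-yn-1-yl]oxy}pent-1-yn-3-ol
Conditions: K2CO3 (0.3 equiv), MeOH–THF, 0 °C
Reagents that add atoms: none
Why: Carbonate-catalysed methanolysis should cleave the O–SiMe3 ether and protodesilylate the alkynyl C–SiMe3 group while the hindered aryl TIPS ether and the base-stable ynol ether remain.

Step 12
Reactants: 30 the propargylic alcohol
Product: 31 (5S)-5-[2-methoxy-4-(triisopropylsilyloxy)phenyl]-5-{[(4R)-7-methyl-4-(prop-1-en-2-yl)oct-6-en-1-yn-1-yl]oxy}pent-1-yn-3-one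
Conditions: activated MnO2, CH2Cl2, rt; used without delay
Reagents that add atoms: none
Why: Manganese dioxide oxidation of the propargylic alcohol runs under neutral conditions, so the acid-sensitive ynol ether and the β-alkoxy ketone should survive, and it removes the uncontrolled carbinol centre.

Step 13
Reactants: 32 3-phenylisoxazole; 33 triisopropylsilyl trifluoromethanesulfonate
Product: 36 triisopropylsilyl ethynyl ether, via 5-lithio-3-phenylisoxazole 34 (not isolated), via lithium ethynolate 35 (not isolated)
Conditions: n-BuLi (1.0 equiv), THF, −78 °C; then iPr3SiOTf, −78 → 0 °C; distillation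
Reagents that add atoms: triisopropylsilyl trifluoromethanesulfonate, CC(C)[Si](OS(=O)(=O)C(F)(F)F)(C(C)C)C(C)C
Why: Lithiation of the isoxazole at C5 should trigger the base-induced ring fragmentation of 5-metalated 3-substituted isoxazoles to a nitrile and an ynolate, and the hard, bulky silyl triflate should trap the ynolate at oxygen (O-silylation of ynolates) to give the siloxyalkyne.

Step 14
Reactants: 31 the (S)-ynol ether–ynone diyne; 36 triisopropylsilyl ethynyl ether
Product: 37 (2S)-2-[2-methoxy-4-(triisopropylsilyloxy)phenyl]-8-[(2R)-5-methyl-2-(prop-1-en-2-yl)hex-4-en-1-yl]-7-(triisopropylsilyloxy)chroman-4-one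
Conditions: [Rh(cod)2]BF4 (10 mol%), rac-BINAP (10 mol%), pre-treated with H2 then Ar; 36 (3 equiv); slow addition of 31; CH2Cl2, rt
Reagents that add atoms: triisopropylsilyl ethynyl ether, C#CO[Si](C(C)C)(C(C)C)C(C)C
Why: Proposed new method: the cationic Rh(I)–bisphosphine fragment should bind both alkynes of the 1,7-diyne and undergo oxidative cyclisation to a rhodacyclopentadiene, which forms C4a–C8a and thereby closes the six-membered pyranone ring C over the tether O1–C2–C3–C4; the siloxyalkyne then inserts into the Rh–C5 bond (C5–C6) and C7–C8 reductive elimination closes the benzene ring A, a formal [2+2+2] cycloaddition. The closest known reaction type is the Rh(I)- or Ru-catalysed [2+2+2] cycloaddition of tethered 1,6- and 1,7-diynes with terminal alkynes, alkoxyalkynes and ynamides to fused arenes, but a diyne that combines an ynol ether with an ynone, and a siloxyalkyne as the third partner, have not been used. No stereocentre is formed, C2 and the lavandulyl centre are spectators, and room temperature keeps the benzylic alkynyl ether from its [3,3] shift. The step needs one orientation of the siloxyalkyne (oxygen on C7 next to C8, not on C6), which the substrate should secure by matched polarity, since the nucleophilic CH terminus of the siloxyalkyne pairs with the electrophilic β-carbon C5 of the ynone and its oxygen-bearing carbon with the nucleophilic β-carbon C8 of the tethered ynol ether, and by sterics, since insertion occurs at the unhindered Rh–C5(H) bond with the bulky silyloxy carbon placed on rhodium. The crowded C7–C8 bond is then formed last, in an intramolecular reductive elimination that has no alternative. Chemoselectivity against diyne homo-coupling relies on the intramolecular first step, an excess of the siloxyalkyne and slow addition of the diyne.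

Step 15
Reactants: 37 the bis-TIPS flavanone
Product: 38 alopecurone G, (2S)-7-hydroxy-2-(4-hydroxy-2-methoxyphenyl)-8-[(2R)-5-methyl-2-(prop-1-en-2-yl)hex-4-en-1-yl]chroman-4-one
Conditions: Bu4NF (2.5 equiv), AcOH (3 equiv), THF, 0 °C
Reagents that add atoms: none
Why: Fluoride-induced cleavage of both aryl silyl ethers, buffered with acetic acid so that the phenoxides are protonated at once, should give the target without base-induced ring opening of the flavanone to the chalcone and hence without loss of configuration at C2.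

**Compound list**

1 | 4-hydroxy-2-methoxybenzaldehyde | COc1cc(O)ccc1C=O | starting material
2 | chlorotriisopropylsilane | CC(C)[Si](Cl)(C(C)C)C(C)C | starting material
3 | 2-methoxy-4-(triisopropylsilyloxy)benzaldehyde | COc1cc(O[Si](C(C)C)(C(C)C)C(C)C)ccc1C=O | intermediate
4 | (−)-B-allyldiisopinocampheylborane | C=CCB([C@@H]1C[C@@H]2C[C@H]([C@H]1C)C2(C)C)[C@@H]1C[C@@H]2C[C@H]([C@H]1C)C2(C)C | starting material
5 | diisopinocampheylborinate of alcohol 6 (not isolated) | C=CC[C@H](OB([C@@H]1C[C@@H]2C[C@H]([C@H]1C)C2(C)C)[C@@H]1C[C@@H]2C[C@H]([C@H]1C)C2(C)C)c1ccc(O[Si](C(C)C)(C(C)C)C(C)C)cc1OC | intermediate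
6 | (1S)-1-[2-methoxy-4-(triisopropylsilyloxy)phenyl]but-3-en-1-ol | C=CC[C@H](O)c1ccc(O[Si](C(C)C)(C(C)C)C(C)C)cc1OC | intermediate
7 | trichloroethylene | ClC=C(Cl)Cl | starting material
8 | potassium alkoxide of 6 (not isolated) | [K+].C=CC[C@H]([O-])c1ccc(O[Si](C(C)C)(C(C)C)C(C)C)cc1OC | intermediate
9 | {4-[(1S)-1-{[(E)-1,2-dichloroethenyl]oxy}but-3-en-1-yl]-3-methoxyphenoxy}triisopropylsilane | C=CC[C@H](O/C(Cl)=C\Cl)c1ccc(O[Si](C(C)C)(C(C)C)C(C)C)cc1OC | intermediate
10 | sodium periodate | [Na+].[O-]I(=O)(=O)=O | starting material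
11 | (2RS,4S)-4-{[(E)-1,2-dichloroethenyl]oxy}-4-[2-methoxy-4-(triisopropylsilyloxy)phenyl]butane-1,2-diol (not isolated) | OCC(O)C[C@H](O/C(Cl)=C\Cl)c1ccc(O[Si](C(C)C)(C(C)C)C(C)C)cc1OC | intermediate
12 | (3S)-3-{[(E)-1,2-dichloroethenyl]oxy}-3-[2-methoxy-4-(triisopropylsilyloxy)phenyl]propanal | O=CC[C@H](O/C(Cl)=C\Cl)c1ccc(O[Si](C(C)C)(C(C)C)C(C)C)cc1OC | intermediate
13 | lithium (trimethylsilyl)acetylide | [Li]C#C[Si](C)(C)C | starting material
14 | chlorotrimethylsilane | C[Si](C)(C)Cl | starting material
15 | lithium alkoxide of the acetylide adduct (not isolated) | [Li+].[O-]C(C[C@H](O/C(Cl)=C\Cl)c1ccc(O[Si](C(C)C)(C(C)C)C(C)C)cc1OC)C#C[Si](C)(C)C | intermediate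
16 | (1S,3RS)-1-{[(E)-1,2-dichloroethenyl]oxy}-1-[2-methoxy-4-(triisopropylsilyloxy)phenyl]-3-(trimethylsilyloxy)-5-(trimethylsilyl)pent-4-yne | C[Si](C)(C)OC(C[C@H](O/C(Cl)=C\Cl)c1ccc(O[Si](C(C)C)(C(C)C)C(C)C)cc1OC)C#C[Si](C)(C)C | intermediate
17 | (S)-4-benzyloxazolidin-2-one | O=C1OC[C@H](Cc2ccccc2)N1 | starting material
18 | 3-methylbut-2-enoyl chloride | CC(C)=CC(Cl)=O | starting material
19 | lithium salt of 17 (not isolated) | [Li]N1C(=O)OC[C@@H]1Cc1ccccc1 | intermediate
20 | (4S)-4-benzyl-3-(3-methylbut-2-enoyl)oxazolidin-2-one | CC(C)=CC(=O)N1C(=O)OC[C@@H]1Cc1ccccc1 | intermediate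
21 | prenyl bromide (1-bromo-3-methylbut-2-ene) | CC(C)=CCBr | starting material
22 | sodium (Z)-dienolate of 20 (not isolated) | [Na+].C=C(C)/C=C(\[O-])N1C(=O)OC[C@@H]1Cc1ccccc1 | intermediate
23 | (4S)-4-benzyl-3-[(2S)-5-methyl-2-(prop-1-en-2-yl)hex-4-enoyl]oxazolidin-2-one | C=C(C)[C@H](CC=C(C)C)C(=O)N1C(=O)OC[C@@H]1Cc1ccccc1 | intermediate
24 | (S)-lavandulol | C=C(C)[C@H](CC=C(C)C)CO | intermediate
25 | trifluoromethanesulfonic anhydride | O=S(=O)(OS(=O)(=O)C(F)(F)F)C(F)(F)F | starting material
26 | (S)-lavandulyl trifluoromethanesulfonate | C=C(C)[C@H](CC=C(C)C)COS(=O)(=O)C(F)(F)F | intermediate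
27 | chloroalkynyl ether from 16 (not isolated) | C[Si](C)(C)OC(C[C@H](OC#CCl)c1ccc(O[Si](C(C)C)(C(C)C)C(C)C)cc1OC)C#C[Si](C)(C)C | intermediate
28 | lithium alkynyl ether from 16 (not isolated) | C[Si](C)(C)OC(C[C@H](OC#C[Li])c1ccc(O[Si](C(C)C)(C(C)C)C(C)C)cc1OC)C#C[Si](C)(C)C | intermediate
29 | (1S,3RS)-1-[2-methoxy-4-(triisopropylsilyloxy)phenyl]-1-{[(4R)-7-methyl-4-(prop-1-en-2-yl)oct-6-en-1-yn-1-yl]oxy}-3-(trimethylsilyloxy)-5-(trimethylsilyl)pent-4-yne | C=C(C)[C@H](CC=C(C)C)CC#CO[C@H](c1ccc(O[Si](C(C)C)(C(C)C)C(C)C)cc1OC)CC(O[Si](C)(C)C)C#C[Si](C)(C)C | intermediate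
30 | (3RS,5S)-5-[2-methoxy-4-(triisopropylsilyloxy)phenyl]-5-{[(4R)-7-methyl-4-(prop-1-en-2-yl)oct-6-en-1-yn-1-yl]oxy}pent-1-yn-3-ol | C=C(C)[C@H](CC=C(C)C)CC#CO[C@H](c1ccc(O[Si](C(C)C)(C(C)C)C(C)C)cc1OC)CC(O)C#C | intermediate
31 | (5S)-5-[2-methoxy-4-(triisopropylsilyloxy)phenyl]-5-{[(4R)-7-methyl-4-(prop-1-en-2-yl)oct-6-en-1-yn-1-yl]oxy}pent-1-yn-3-one | C=C(C)[C@H](CC=C(C)C)CC#CO[C@H](c1ccc(O[Si](C(C)C)(C(C)C)C(C)C)cc1OC)CC(=O)C#C | intermediate
32 | 3-phenylisoxazole | c1ccc(-c2ccon2)cc1 | starting material
33 | triisopropylsilyl trifluoromethanesulfonate | CC(C)[Si](OS(=O)(=O)C(F)(F)F)(C(C)C)C(C)C | starting material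
34 | 5-lithio-3-phenylisoxazole (not isolated) | [Li]c1cc(-c2ccccc2)no1 | intermediate
35 | lithium ethynolate (not isolated) | [Li+].[O-]C#C | intermediate
36 | triisopropylsilyl ethynyl ether | C#CO[Si](C(C)C)(C(C)C)C(C)C | intermediate
37 | (2S)-2-[2-methoxy-4-(triisopropylsilyloxy)phenyl]-8-[(2R)-5-methyl-2-(prop-1-en-2-yl)hex-4-en-1-yl]-7-(triisopropylsilyloxy)chroman-4-one | C=C(C)[C@H](CC=C(C)C)Cc1c(O[Si](C(C)C)(C(C)C)C(C)C)ccc2c1O[C@H](c1ccc(O[Si](C(C)C)(C(C)C)C(C)C)cc1OC)CC2=O | intermediate
38 | alopecurone G | C=C(C)[C@H](CC=C(C)C)Cc1c(O)ccc2c1O[C@H](c1ccc(O)cc1OC)CC2=O | target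

**Step count and risks**

Total step count: 15. Longest linear sequence: 10 (steps 1–5, 10, 11, 12, 14, 15).

Steps most likely to fail:

1. Step 14 (proposed new method). The siloxyalkyne may insert with the reverse orientation and place the oxygen on C6. The diyne may oligomerise before the third alkyne is taken up. The Lewis-acidic cationic rhodium may ionise the electron-rich benzylic C–O bond or promote the sigmatropic shift of the alkynyl ether. Fallback with known chemistry, setting out from triflate 26 and coming back at 37: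
   - Ortho-lithiation of commercial 1,3-bis(methoxymethoxy)benzene at C2 (n-BuLi, THF, 0 °C) and alkylation with 26 would give 2-[(2R)-lavandulyl]-1,3-bis(methoxymethoxy)benzene F1.
   - A second ortho-lithiation at C4 and acylation with N-methoxy-N-methylacetamide would give the acetophenone F2.
   - Brief treatment with dilute HCl in methanol at 0 °C would give the resacetophenone F3, and silylation of the non-chelated 4-hydroxyl (iPr3SiCl, imidazole) the mono-TIPS ether F4.
   - Condensation with DMF dimethyl acetal would give the enaminone F5, which cyclises under mild acid with loss of dimethylamine to 8-lavandulyl-7-(triisopropylsilyloxy)chromone F6.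
   - The B ring would come from 4-bromo-3-methoxyphenol through its TIPS ether, the aryl bromide F7, and bromine–lithium exchange and borylation to the boronic acid F8.
   - A rhodium(I)-catalysed enantioselective 1,4-addition of F8 to F6 (Hayashi–Miyaura reaction, electron-poor atropisomeric bisphosphine of the ligand antipode that leads to the 2S series) would give 37, from which step 15 follows.

2. Step 10. The homoallylic triflate may ionise with participation of the isopropenyl double bond before the slow SN2 reaction at the β-branched carbon takes place. The lithium alkoxyacetylide may decompose on warming. Butyllithium may attack the O–SiMe3 group. The fallback sets out from alcohol 24 and from the lithium alkynyl ether 28 (made from 16 as in step 10) and comes back at 29. Appel iodination of 24 (I2, PPh3, imidazole) would give the storable, non-ionising (S)-lavandulyl iodide F9, and 28 would be alkylated with F9 in THF–HMPA between −78 °C and rt. The C–C bond is then formed by activating the acetylide in a dipolar aprotic medium instead of relying on a super-leaving group at low temperature.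

3. Step 13. The ambident ethynolate may be silylated on carbon and give the silylketene. Butyllithium or the ynolate may add to the benzonitrile set free. The volatile product may be lost on isolation. The fallback sets out from trichloroethylene 7 and commercial triisopropylsilanol and comes back at 36; it makes the Si–O bond before the triple bond, so that O- versus C-silylation no longer arises. Potassium triisopropylsilanolate (silanol, KH, THF) and 7 would give (E)-1,2-dichlorovinyl triisopropylsilyl ether F10. Treatment with n-BuLi (2 equiv, −78 °C) and a methanol quench at −78 °C would then give 36.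

**Further compounds**

F1 | step 14 | 2-[(2R)-5-methyl-2-(prop-1-en-2-yl)hex-4-en-1-yl]-1,3-bis(methoxymethoxy)benzene | C=C(C)[C@H](CC=C(C)C)Cc1c(OCOC)cccc1OCOC
F2 | step 14 | 1-{2,4-bis(methoxymethoxy)-3-[(2R)-5-methyl-2-(prop-1-en-2-yl)hex-4-en-1-yl]phenyl}ethanone | C=C(C)[C@H](CC=C(C)C)Cc1c(OCOC)ccc(C(C)=O)c1OCOC
F3 | step 14 | 1-{2,4-dihydroxy-3-[(2R)-5-methyl-2-(prop-1-en-2-yl)hex-4-en-1-yl]phenyl}ethanone | C=C(C)[C@H](CC=C(C)C)Cc1c(O)ccc(C(C)=O)c1O
F4 | step 14 | 1-{2-hydroxy-3-[(2R)-5-methyl-2-(prop-1-en-2-yl)hex-4-en-1-yl]-4-(triisopropylsilyloxy)phenyl}ethanone | C=C(C)[C@H](CC=C(C)C)Cc1c(O[Si](C(C)C)(C(C)C)C(C)C)ccc(C(C)=O)c1O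
F5 | step 14 | (E)-3-(dimethylamino)-1-{2-hydroxy-3-[(2R)-5-methyl-2-(prop-1-en-2-yl)hex-4-en-1-yl]-4-(triisopropylsilyloxy)phenyl}prop-2-en-1-one | C=C(C)[C@H](CC=C(C)C)Cc1c(O[Si](C(C)C)(C(C)C)C(C)C)ccc(C(=O)/C=C/N(C)C)c1O
F6 | step 14 | 8-[(2R)-5-methyl-2-(prop-1-en-2-yl)hex-4-en-1-yl]-7-(triisopropylsilyloxy)-4H-chromen-4-one | C=C(C)[C@H](CC=C(C)C)Cc1c(O[Si](C(C)C)(C(C)C)C(C)C)ccc2c1occc2=O
F7 | step 14 | (4-bromo-3-methoxyphenoxy)triisopropylsilane | COc1cc(O[Si](C(C)C)(C(C)C)C(C)C)ccc1Br
F8 | step 14 | [2-methoxy-4-(triisopropylsilyloxy)phenyl]boronic acid | COc1cc(O[Si](C(C)C)(C(C)C)C(C)C)ccc1B(O)O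
F9 | step 10 | (S)-lavandulyl iodide, (2S)-1-iodo-5-methyl-2-(prop-1-en-2-yl)hex-4-ene | C=C(C)[C@H](CC=C(C)C)CI
F10 | step 13 | (E)-1,2-dichlorovinyl triisopropylsilyl ether | Cl/C=C(/Cl)O[Si](C(C)C)(C(C)C)C(C)C
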